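**Strategy.** The oxolane ring (O–C6–C7–C8–C9, chain numbered from the pentyl terminus) carries the C6 pentyl and C7 hydroxyl cis to each other and trans to the C9 side chain. This pattern is disconnected at C5–C6 and O–C7 as a cis-fused oxetane, so one Paternò–Büchi photocycloaddition of pentanal across the C6=C7 enol ether of a (2R)-2-substituted 2,3-dihydrofuran forms both bonds, the four-membered ring and the C6/C7 stereocentres. The precursor already holds the C10 laurate; its C9 and C10 centres come from (R,R)-diepoxybutane, and O10 is capped before the ring oxygen O9 is released, so that Mo(CO)6-catalysed cycloisomerisation and acylation are unambiguous. Silyl iodide opening at C5 and Bu3SnH reduction finish.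

Key step: step 7

Assumption: (2R,2'R)-2,2'-bioxirane (the D-threitol-derived enantiomer of 1,2:3,4-diepoxybutane) is taken as a purchasable single enantiomer; both C5 epimers formed in step 7 are carried on together, since C5 becomes a CH2 group in step 9.

**Step 1**
Reactants: 1 8-bromooct-1-ene; 2 (2R,2'R)-2,2'-bioxirane
Product: 4 (1R)-1-[(2R)-oxiran-2-yl]dec-9-en-1-ol, via oct-7-enylmagnesium bromide 3 (not isolated)
Conditions: 1, Mg, THF, rt; then slow addition to 2 (2.5 equiv), CuI (10 mol %), THF, −40 → −20 °C; aq NH4Cl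
Reagents that add atoms: none
Why: CuI-catalysed Grignard opening of an epoxide by SN2 at the unhindered CH2 terminus (C11), with the twofold-symmetric bis-epoxide in excess so that only one oxirane reacts; C9 and C10 are taken over unchanged from 2 because neither stereocentre is attacked.

**Step 2**
Reactants: 4 (1R)-1-[(2R)-oxiran-2-yl]dec-9-en-1-ol
Product: 5 tert-butyl(dimethyl){[(1R)-1-[(2R)-oxiran-2-yl]dec-9-en-1-yl]oxy}silane
Conditions: TBSCl, imidazole, DMF, 0 °C → rt
Reagents that add atoms: tert-butyl(chloro)dimethylsilane, CC(C)(C)[Si](C)(C)Cl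
Why: Imidazole-mediated silylation (Corey protocol) caps O10, so that O9, still latent in the epoxide, will later be the only free hydroxyl; the epoxide tolerates these non-nucleophilic conditions.

**Step 3**
Reactants: 5 tert-butyl(dimethyl){[(1R)-1-[(2R)-oxiran-2-yl]dec-9-en-1-yl]oxy}silane; 6 acetylene
Product: 8 (4R,5R)-5-{[tert-butyl(dimethyl)silyl]oxy}tetradec-13-en-1-yn-4-ol, via lithium acetylide 7 (not isolated)
Conditions: 6 (excess), n-BuLi, THF, −78 °C; BF3·OEt2, −78 °C; then 5, −78 °C; H2O
Reagents that add atoms: none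
Why: Yamaguchi–Hirao alkynylation, in which the lithium acetylide–BF3 reagent opens the BF3-activated terminal epoxide by SN2 at C8 without free basic alkoxide being present (no silyl migration), so C9 keeps its configuration and emerges as the homopropargylic alcohol.

**Step 4**
Reactants: 8 (4R,5R)-5-{[tert-butyl(dimethyl)silyl]oxy}tetradec-13-en-1-yn-4-ol
Product: 9 tert-butyl{[(1R)-1-[(2R)-2,3-dihydrofuran-2-yl]dec-9-en-1-yl]oxy}dimethylsilane
Conditions: Mo(CO)6 (25 mol %), Et3N, Et2O, hν (350 nm) to preform (Et3N)Mo(CO)5; then 8, rt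
Reagents that add atoms: none
Why: McDonald alkynol cycloisomerisation: the terminal alkyne rearranges on zerovalent molybdenum to a vinylidene, O9–H adds to its electrophilic carbon (the former alkyne terminus, C6) in an overall 5-endo closure and proton transfer by Et3N releases the C6=C7 enol ether, while the silyl ether, the terminal alkene and both stereocentres are bystanders.

**Step 5**
Reactants: 9 tert-butyl{[(1R)-1-[(2R)-2,3-dihydrofuran-2-yl]dec-9-en-1-yl]oxy}dimethylsilane
Product: 10 (1R)-1-[(2R)-2,3-dihydrofuran-2-yl]dec-9-en-1-ol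
Conditions: TBAF, THF, 0 °C → rt
Reagents that add atoms: none
Why: Fluoride-induced Si–O cleavage under non-acidic conditions, which the acid-labile enol ether survives; C10 is not touched.

**Step 6**
Reactants: 10 (1R)-1-[(2R)-2,3-dihydrofuran-2-yl]dec-9-en-1-ol; 11 dodecanoyl chloride
Product: 12 (1R)-1-[(2R)-2,3-dihydrofuran-2-yl]dec-9-en-1-yl dodecanoate
Conditions: 11, Et3N (excess), DMAP (cat.), CH2Cl2, 0 °C → rt
Reagents that add atoms: none
Why: DMAP-catalysed O-acylation with an acid chloride in excess Et3N, basic throughout so that the enol ether neither hydrolyses nor adds the alcohol, with retention at C10 since only the O–H bond is replaced.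

**Step 7**
Reactants: 12 (1R)-1-[(2R)-2,3-dihydrofuran-2-yl]dec-9-en-1-yl dodecanoate; 13 pentanal
Product: 14 (1R)-1-[(1S,3R,5S,7S)-7-butyl-2,6-dioxabicyclo[3.2.0]heptan-3-yl]dec-9-en-1-yl dodecanoate
Conditions: 13 (10 equiv), benzene, hν (300 nm, quartz), 10–15 °C, Ar
Reagents that add atoms: none
Why: Paternò–Büchi (2+2) photocycloaddition, the reaction type known for aliphatic aldehydes with 2,3-dihydrofuran: n,π*-excited pentanal attacks with its electrophilic oxygen the nucleophilic β-carbon C7 of the enol ether, giving a 1,4-biradical whose C6 radical is stabilised by the ring oxygen, and radical recombination then forms C5–C6. The oxetane is closed by this biradical coupling as a four-membered ring fused to the oxolane at C6–C7; no other ring forms. C6 and C7 are set together: the fusion can only be cis, and both new bonds should enter on the face of the five-membered ring opposite the C9 substituent, the only stereocentre on that ring, so that the carbon substituent at C6 and the oxygen at C7 end up trans to the side chain; C5 forms as an epimer mixture (exo-butyl epimer named) that is erased in step 9. Regioselectivity (oxygen to C7, not C6) follows from the stability of the α-oxy radical at C6. Chemoselectivity for the enol ether over the terminal C18=C19 alkene rests on the much higher reactivity of the electron-rich double bond towards the excited carbonyl, the laurate does not absorb at 300 nm, and the excess of pentanal makes up for its own γ-hydrogen (Norrish) cleavage.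

**Step 8**
Reactants: 14 (1R)-1-[(1S,3R,5S,7S)-7-butyl-2,6-dioxabicyclo[3.2.0]heptan-3-yl]dec-9-en-1-yl dodecanoate
Product: 15 (1R)-1-[(2R,4S,5R)-5-[(1R)-1-iodopentyl]-4-[(trimethylsilyl)oxy]oxolan-2-yl]dec-9-en-1-yl dodecanoate
Conditions: TMSI (1.1 equiv), 2-methylbut-2-ene, CH2Cl2, −78 → −40 °C; Et3N quench, filtration through Et3N-deactivated silica
Reagents that add atoms: iodotrimethylsilane, C[Si](C)(C)I
Why: Silyl iodide cleavage of a strained ether: the oxetane oxygen, the most Lewis-basic ether oxygen present, is silylated and iodide opens the silyloxonium ion by SN2 at C5, the oxetane carbon outside the oxolane ring and away from the C9 side chain (attack at the ring-fusion carbon C7 would have to come from beneath the oxolane on the face carrying that chain), so the C7–O bond and the C7 configuration are retained, the inverted C5 centre is irrelevant, and the ester is inert at this temperature.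

**Step 9**
Reactants: 15 (1R)-1-[(2R,4S,5R)-5-[(1R)-1-iodopentyl]-4-[(trimethylsilyl)oxy]oxolan-2-yl]dec-9-en-1-yl dodecanoate
Product: 17 (1R)-1-[(2R,4S,5S)-4-hydroxy-5-pentyloxolan-2-yl]dec-9-en-1-yl dodecanoate, via target trimethylsilyl ether 16 (not isolated)
Conditions: Bu3SnH (1.5 equiv), AIBN (cat.), toluene, 80 °C; then 0.5 M aq HCl, THF, 0 °C
Reagents that add atoms: none
Why: Radical chain dehalogenation with Bu3SnH replaces the C5 iodide by hydrogen without touching the ester or the remote terminal alkene (no five- or six-membered radical cyclisation is available) and removes the only uncontrolled stereocentre, after which dilute acid hydrolyses the labile trimethylsilyl ether to the C7 alcohol with no risk of acyl migration from the trans-disposed O10.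

**Compound list**
1 | 8-bromooct-1-ene | C=CCCCCCCBr | starting material
2 | (2R,2'R)-2,2'-bioxirane | C1O[C@H]1[C@H]1CO1 | starting material
3 | oct-7-enylmagnesium bromide (not isolated) | C=CCCCCCC[Mg]Br | intermediate
4 | (1R)-1-[(2R)-oxiran-2-yl]dec-9-en-1-ol | C=CCCCCCCC[C@@H](O)[C@H]1CO1 | intermediate
5 | tert-butyl(dimethyl){[(1R)-1-[(2R)-oxiran-2-yl]dec-9-en-1-yl]oxy}silane | C=CCCCCCCC[C@@H](O[Si](C)(C)C(C)(C)C)[C@H]1CO1 | intermediate
6 | acetylene | C#C | starting material
7 | lithium acetylide (not isolated) | [Li]C#C | intermediate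
8 | (4R,5R)-5-{[tert-butyl(dimethyl)silyl]oxy}tetradec-13-en-1-yn-4-ol | C=CCCCCCCC[C@@H](O[Si](C)(C)C(C)(C)C)[C@H](O)CC#C | intermediate
9 | tert-butyl{[(1R)-1-[(2R)-2,3-dihydrofuran-2-yl]dec-9-en-1-yl]oxy}dimethylsilane | C=CCCCCCCC[C@@H](O[Si](C)(C)C(C)(C)C)[C@H]1CC=CO1 | intermediate
10 | (1R)-1-[(2R)-2,3-dihydrofuran-2-yl]dec-9-en-1-ol | C=CCCCCCCC[C@@H](O)[C@H]1CC=CO1 | intermediate
11 | dodecanoyl chloride | CCCCCCCCCCCC(Cl)=O | starting material
12 | (1R)-1-[(2R)-2,3-dihydrofuran-2-yl]dec-9-en-1-yl dodecanoate (key-step precursor) | C=CCCCCCCC[C@@H](OC(=O)CCCCCCCCCCC)[C@H]1CC=CO1 | intermediate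
13 | pentanal | CCCCC=O | starting material
14 | (1R)-1-[(1S,3R,5S,7S)-7-butyl-2,6-dioxabicyclo[3.2.0]heptan-3-yl]dec-9-en-1-yl dodecanoate (key-step product; exo-butyl epimer drawn, the 7R epimer is expected alongside) | C=CCCCCCCC[C@@H](OC(=O)CCCCCCCCCCC)[C@H]1C[C@@H]2O[C@@H](CCCC)[C@@H]2O1 | intermediate
15 | (1R)-1-[(2R,4S,5R)-5-[(1R)-1-iodopentyl]-4-[(trimethylsilyl)oxy]oxolan-2-yl]dec-9-en-1-yl dodecanoate (iodide epimer derived from the drawn epimer of 14) | C=CCCCCCCC[C@@H](OC(=O)CCCCCCCCCCC)[C@H]1C[C@H](O[Si](C)(C)C)[C@H]([C@H](I)CCCC)O1 | intermediate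
16 | (1R)-1-[(2R,4S,5S)-5-pentyl-4-[(trimethylsilyl)oxy]oxolan-2-yl]dec-9-en-1-yl dodecanoate (not isolated) | C=CCCCCCCC[C@@H](OC(=O)CCCCCCCCCCC)[C@H]1C[C@H](O[Si](C)(C)C)[C@H](CCCCC)O1 | intermediate
17 | (1R)-1-[(2R,4S,5S)-4-hydroxy-5-pentyloxolan-2-yl]dec-9-en-1-yl dodecanoate | C=CCCCCCCC[C@@H](OC(=O)CCCCCCCCCCC)[C@H]1C[C@H](O)[C@H](CCCCC)O1 | target

**Step count.** Total: 9 steps. Longest linear sequence: 9 steps (1 and 2 to 17).

**Steps most likely to fail**

1. Step 7 (key step). What may go wrong: excited pentanal is lost to γ-hydrogen cleavage and hydrogen abstraction faster than the enol ether intercepts it; the aldehyde adds to both faces of the ring because the C9 substituent is remote from C6=C7; or some adduct forms with the reversed orientation. Fallback, setting out from 12 and coming back at 17: the enol ether of 12 would be epoxidised with dimethyldioxirane (acetone/CH2Cl2, −78 → 0 °C) on the face anti to the C9 substituent to give the 1,2-anhydro compound (1R)-1-[(1R,3R,5S)-2,6-dioxabicyclo[3.1.0]hexan-3-yl]dec-9-en-1-yl dodecanoate F1. F1 would then be opened at the acetal carbon C6 with tripentylaluminium (CH2Cl2, −78 → 0 °C). The alane ionises the epoxide and transfers pentyl from the aluminium held on O7, that is on the same face as the oxygen (syn-selective alane opening of glycal epoxides), which should give the C6/C7-cis product 17 directly and makes steps 8 and 9 unnecessary.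

2. Step 8. What may go wrong: iodide enters at the ring-fusion carbon C7 instead of C5 (most likely for the endo-butyl epimer, whose C5 rear side is screened by the oxolane ring), or adventitious HI adds to the terminal alkene. Fallback, setting out from 12 and coming back at 17, which avoids the oxetane altogether: 12 would be epoxidised with dimethyldioxirane as above and the crude epoxide F1 opened in methanol to the methyl furanoside (1R)-1-[(2R,4S,5S)-4-hydroxy-5-methoxyoxolan-2-yl]dec-9-en-1-yl dodecanoate F2 (anomer from anti opening drawn; either anomer serves). TESCl and imidazole in DMF would give (1R)-1-[(2R,4S,5S)-5-methoxy-4-[(triethylsilyl)oxy]oxolan-2-yl]dec-9-en-1-yl dodecanoate F3. Substitution of the anomeric methoxy group with (C5H11)2CuLi and BF3·OEt2 (Et2O, −78 °C) passes through the C6 oxocarbenium ion, for which inside attack cis to the C7 silyloxy group and trans to the C9 substituent is the expected course, giving (1R)-1-[(2R,4S,5S)-5-pentyl-4-[(triethylsilyl)oxy]oxolan-2-yl]dec-9-en-1-yl dodecanoate F4. 0.5 M aq HCl in THF would then release 17.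

3. Step 4. What may go wrong: catalyst turnover stalls through decomposition of the amine–pentacarbonyl complex or slow vinylidene formation next to the bulky silyloxy group, leaving 8 unchanged or oligomerised. Fallback, setting out from 5 and coming back at 9, replacing steps 3 and 4: epoxide 5 would be opened at C8 with LiCH2CN (from MeCN and n-BuLi, THF, −78 → −20 °C, quenched cold) to give (4R,5R)-5-{[tert-butyl(dimethyl)silyl]oxy}-4-hydroxytetradec-13-enenitrile F5. Reduction with i-Bu2AlH (CH2Cl2, −78 °C, aqueous citric acid work-up) would deliver the aldehyde as its lactol (5R)-5-[(1R)-1-{[tert-butyl(dimethyl)silyl]oxy}dec-9-en-1-yl]oxolan-2-ol F6. Mesylation and elimination in one pot (MsCl, Et3N, CH2Cl2, −40 °C → reflux), the standard lactol-to-glycal dehydration, would give 9.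

**Further compounds**
F1 | step 7 | (1R)-1-[(1R,3R,5S)-2,6-dioxabicyclo[3.1.0]hexan-3-yl]dec-9-en-1-yl dodecanoate | C=CCCCCCCC[C@@H](OC(=O)CCCCCCCCCCC)[C@H]1C[C@@H]2O[C@@H]2O1
F2 | step 8 | (1R)-1-[(2R,4S,5S)-4-hydroxy-5-methoxyoxolan-2-yl]dec-9-en-1-yl dodecanoate | C=CCCCCCCC[C@@H](OC(=O)CCCCCCCCCCC)[C@H]1C[C@H](O)[C@@H](OC)O1
F3 | step 8 | (1R)-1-[(2R,4S,5S)-5-methoxy-4-[(triethylsilyl)oxy]oxolan-2-yl]dec-9-en-1-yl dodecanoate | C=CCCCCCCC[C@@H](OC(=O)CCCCCCCCCCC)[C@H]1C[C@H](O[Si](CC)(CC)CC)[C@@H](OC)O1
F4 | step 8 | (1R)-1-[(2R,4S,5S)-5-pentyl-4-[(triethylsilyl)oxy]oxolan-2-yl]dec-9-en-1-yl dodecanoate | C=CCCCCCCC[C@@H](OC(=O)CCCCCCCCCCC)[C@H]1C[C@H](O[Si](CC)(CC)CC)[C@H](CCCCC)O1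
F5 | step 4 | (4R,5R)-5-{[tert-butyl(dimethyl)silyl]oxy}-4-hydroxytetradec-13-enenitrile | C=CCCCCCCC[C@@H](O[Si](C)(C)C(C)(C)C)[C@H](O)CCC#N
F6 | step 4 | (5R)-5-[(1R)-1-{[tert-butyl(dimethyl)silyl]oxy}dec-9-en-1-yl]oxolan-2-ol | C=CCCCCCCC[C@@H](O[Si](C)(C)C(C)(C)C)[C@H]1CCC(O)O1
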